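**Retrosynthetic overview**

1. Ring B (the 4,4-dimethylcyclohexadienone ring) is cut at the two bonds that join the carbonyl carbons flanking C(CH3)2 to their other ring neighbours. This gives a dimethylmalonyl C3 unit (dimethyl 2,2-dimethylmalonate) and a 1-aryl-6-methylheptane-3,5-dione.
2. That diketone is cut between its central CH2 and the ring-side carbonyl. This gives the enolate of 3-methylbutan-2-one and a 3,4-dihydrocoumarin (temporary lactone ring C) that ties one phenol oxygen of ring A to the CH2CH2C(=O) arm. All three pieces are joined in one flask.
3. Enabling feature: in ring B the quaternary C(CH3)2 lies between two carbonyl carbons, so it is a non-enolizable 1,3-dielectrophile. The ring carbon bearing the ArCH2 group and the ring carbon bearing the isobutyryl group are the two α-carbons of the single C–OH carbon between them, so they are the γ- and α-sites of a β-diketone dianion. Ring A carries an oxygen ortho to the bridging CH2, which allows the lactone.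
4. The lactone also masks the oxygen para to the benzoyl group, so the prenyl ether can be placed on the less hindered ortho oxygen. The bridging CH2 is in place before ring B exists, so no unsymmetrical methylene coupling is needed.
5. Ring order: ring A is purchased (2,4,6-trihydroxybenzophenone), then temporary ring C is formed (step 1), then ring B is formed last (step 3), with ring C opened in the same operation.

Key step: step 3

Assumption: ring B of the target is one drawn tautomer of an enolized 2-acylcyclohexane-1,3,5-trione; the tautomers interconvert freely, so the route is planned for the equilibrium mixture, and the target has no stereocentre.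

**Step 1**
Reactants: 1 2,4,6-trihydroxybenzophenone; 2 acrylic acid
Product: 3 6-benzoyl-5,7-dihydroxychroman-2-one
Conditions: 2 (1.5 equiv), Amberlyst 15 (sulfonic acid resin), hydroquinone (cat.), toluene/1,4-dioxane, reflux, Dean–Stark
Reagents that add atoms: none
Why: Acid-catalysed Friedel–Crafts hydroarylation (conjugate addition) of acrylic acid by one of the two equivalent free positions of ring A followed by lactonization should give the dihydrocoumarin, the ring closing through the unchelated para-hydroxyl as in Pechmann condensations of 2-acylresorcinols, which leaves both benzoyl-flanking hydroxyls free.

**Step 2**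
Reactants: 3 6-benzoyl-5,7-dihydroxychroman-2-one; 4 prenyl bromide
Product: 5 6-benzoyl-5-hydroxy-7-[(3-methylbut-2-en-1-yl)oxy]chroman-2-one
Conditions: 4 (1.05 equiv), K2CO3 (1.1 equiv), dry acetone, 23 °C
Reagents that add atoms: none
Why: Williamson etherification, in which O-7 is flanked only by H-8 whereas O-5 is buttressed between C-4 and the benzoyl group and stays locked in its hydrogen bond, so one equivalent of 4 should alkylate O-7 (para to the future bridging CH2) and stop at the mono-ether.

**Step 3**
Reactants: 5 6-benzoyl-5-hydroxy-7-[(3-methylbut-2-en-1-yl)oxy]chroman-2-one; 6 3-methylbutan-2-one; 7 dimethyl 2,2-dimethylmalonate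
Product: 10 sarothralin, via ring-opened β-diketone 8 (not isolated), via tetraketo ester 9 (not isolated)
Conditions: 6 (1.05 equiv), LiN(iPr)2 (1.05 equiv), THF, −78 °C; LiN(SiMe3)2 (2.1 equiv), then 5, −78 → 0 °C; LiN(iPr)2 (2.2 equiv), DMPU, −78 → 0 °C; 7 (1.3 equiv), 0 → 50 °C; then 1 M HCl
Reagents that add atoms: none
Why: Proposed new method: the kinetic lithium enolate of 6 should open the aryl lactone of 5 by Claisen acylation (phenoxide as leaving group) to the enolate of β-diketone 8; LiN(iPr)2 then removes a proton from the side-chain CH2 next to the ketone (methylene before the isopropyl methine) to give the 1,3-diketone dianion, whose terminal carbanion is acylated by one ester of 7 (giving 9) and whose central carbon then attacks the second ester. The closest known reaction types are the ester acylation of β-diketone dianions (Hauser–Harris), the Claisen cyclization of 3,5,7-triketo esters to acylphloroglucinols and the classical malonate/acetonedicarboxylate phloroglucinol condensation; what is new is the telescoping of these with the lactone opening into one three-component operation. Ring B closes by a 6-(enolexo)-exo-trig acyl substitution (Dieckmann mode), helped by the gem-dimethyl group; temporary ring C is opened in the same flask. No stereocentre remains, since the CH centre of 9 is lost by enolization. The step needs γ- before α-acylation, C- over O-acylation and Claisen over aldol closure: the first follows from the dianion's terminal carbon being its most basic site, the second from equilibration (LiOMe reopens any enol lactone, while the product is withdrawn as the doubly stabilized triketone anion), the third from the quaternary C(CH3)2 of 7, which leaves no enolizable position for an aldol or aromatization path or for self-condensation. The two lithium phenoxides are spectators and deactivate the diaryl ketone.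

**Compound list**

1 | 2,4,6-trihydroxybenzophenone, (2,4,6-trihydroxyphenyl)(phenyl)methanone | O=C(c1ccccc1)c1c(O)cc(O)cc1O | starting material
2 | acrylic acid (prop-2-enoic acid) | C=CC(=O)O | starting material
3 | 6-benzoyl-5,7-dihydroxychroman-2-one (6-benzoyl-5,7-dihydroxy-3,4-dihydro-2H-chromen-2-one; lactone through the oxygen para to benzoyl) | O=C1CCc2c(O)c(C(=O)c3ccccc3)c(O)cc2O1 | intermediate
4 | prenyl bromide (1-bromo-3-methylbut-2-ene) | CC(C)=CCBr | starting material
5 | 6-benzoyl-5-hydroxy-7-[(3-methylbut-2-en-1-yl)oxy]chroman-2-one | O=C1CCc2c(O)c(C(=O)c3ccccc3)c(OCC=C(C)C)cc2O1 | intermediate
6 | 3-methylbutan-2-one | CC(=O)C(C)C | starting material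
7 | dimethyl 2,2-dimethylmalonate (dimethyl 2,2-dimethylpropanedioate) | COC(=O)C(C)(C)C(=O)OC | starting material
8 | 1-[3-benzoyl-2,6-dihydroxy-4-(3-methylbut-2-en-1-yloxy)phenyl]-6-methylheptane-3,5-dione (present in the flask as its lithium polyanion) | CC(C)C(=O)CC(=O)CCc1c(O)cc(OCC=C(C)C)c(C(=O)c2ccccc2)c1O | intermediate
9 | methyl 4-{[3-benzoyl-2,6-dihydroxy-4-(3-methylbut-2-en-1-yloxy)phenyl]methyl}-2,2,8-trimethyl-3,5,7-trioxononanoate (racemic at C-4, enolized lithium polyanion in the flask) | CC(C)C(=O)CC(=O)C(Cc1c(O)cc(OCC=C(C)C)c(C(=O)c2ccccc2)c1O)C(=O)C(C)(C)C(=O)OC | intermediate
10 | sarothralin (no stereocentre) | CC(C)=CCOc1cc(O)c(CC2=C(O)C(C)(C)C(=O)C(C(=O)C(C)C)=C2O)c(O)c1C(=O)c1ccccc1 | target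

**Summary**

Total step count: 3. Longest linear sequence: 3 steps (1 → 3 → 5 → 10).

**Steps most likely to fail**

Step 3. The telescoped sequence may stall or branch in three ways:
- proton transfer from the freshly formed, acidic diketone to unreacted enolate;
- E1cB opening of the aryl lactone to a ketene that is captured unproductively;
- slow intermolecular acylation of the secondary dianion carbon by the neopentyl-type ester, so that half-reacted or O-acylated material accumulates.

The fallback sets out from 5 and comes back at 10. It runs the three bond formations as separate, individually precedented steps with isolation. Claisen ring opening of 5 with the lithium enolate of 6 (2.1 equiv, THF, −78 → 0 °C) should give β-diketone 8, now isolated. Its polyanion (LiN(iPr)2, 5.2 equiv, THF/DMPU, 0 °C) should be γ-acylated by excess 7 in the Hauser–Harris manner to give tetraketo ester 9, isolated after acidic work-up. Compound 9 is then closed under equilibrating conditions (NaOMe, MeOH, 23–50 °C, or Mg(OMe)2), as in the Claisen cyclization of triketo esters to acylphloroglucinols, to give 10. No compound outside the compound list is made (F0).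

Step 1. Conjugate addition of the benzoyl-deactivated ring to acrylic acid may be sluggish, with acrylic acid oligomerization and a second alkylation at C-8, or the lactone may close through the chelated ortho oxygen. The fallback sets out from 1 and comes back at 3. Pechmann condensation of 1 with ethyl propiolate (ZnCl2, 90 °C) should close through the para oxygen, by the precedent of 2-acylresorcinols, and give 6-benzoyl-5,7-dihydroxy-2H-chromen-2-one F1. Hydrogenation of its C3–C4 double bond (H2, 1 atm, Pd/C, ethyl acetate, 23 °C), before any prenyl group is present, should give 3.

Step 2. Discrimination between O-7 and O-5 may be insufficient, the ambident phenoxide may C-alkylate at C-8, or carbonate may open the lactone. The fallback sets out from 3 and comes back at 5. It replaces phenoxide alkylation by a Mitsunobu etherification with 3-methylbut-2-en-1-ol (PPh3, diisopropyl azodicarboxylate, THF, 0 °C). This is a neutral redox condensation without a free phenoxide, so C-alkylation and base-induced lactone opening are avoided and the bulkier oxyphosphonium electrophile should favour the less hindered O-7. No compound outside the compound list is made (F0).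

**Further compounds**

F0 | step 3 | none | none
F1 | step 1 | 6-benzoyl-5,7-dihydroxy-2H-chromen-2-one | O=c1ccc2c(O)c(C(=O)c3ccccc3)c(O)cc2o1
F0 | step 2 | none | none
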